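## Structural features

The target is a flavan-3-ol. Ring A, a phloroglucinol-type benzene carrying O5 and O7, is fused through C4a and C8a to the dihydropyran ring C. Ring C holds ring B (a pyrogallol unit) on C2 and a secondary hydroxyl on C3, and the C7 phenol carries a 3,4,5-trihydroxybenzoyl ester. C2 and C3 are neighbouring stereocentres, both R, with aryl and hydroxyl cis, which is the less stable relative arrangement. Seven free phenols make the compound sensitive to air under base, the aryl ester at O7 transfers its acyl group easily, and the benzylic C2–O1 bond allows epimerisation once the para phenol of ring B is free. The real difficulty is twofold: the galloyl group must sit on O7 alone, so O7 has to be told apart from O5 (both come from a symmetrical triol) and from the C3 hydroxyl, and the cis C2/C3 pair must be made in one absolute sense. The key step uses the ortho relationship of O1 on C8a and the C4 methylene on C4a: an aryne with its triple bond between C4a and C8a acquires exactly this pattern when the C=O of a formamide adds across it, while C3 (oxygenated) and C2 (arylated) map onto the alpha and carbonyl carbons of an alpha-alkoxy aryl ketone. Ring C can therefore be assembled at the flavylium oxidation level, before any stereocentre exists, and the oxygen on C5 next to the aryne polarises the triple bond so that O1 and C4 arrive the right way round.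

## Logic of the disconnections

From 31 the seven benzyl C–O bonds are cut first, giving 30. One group type then masks every phenol that must end free, and neutral hydrogenolysis removes it without touching the aryl ester or the stereocentres. The gain is a non-polar, oxidation-stable series up to the last step. The demand is an alcohol-free solvent so that the activated O7 ester is not solvolysed.

In 30 the O7–acyl bond is cut, giving 29 and 14. The ester is the most labile function and is made last among the skeletal bonds. The cut removes a third of the carbon atoms and leaves a flavan with two hydroxyls only. The forward step must acylate the phenol and spare the secondary C3 hydroxyl.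

In 29 the C3–H bond is cut and the C2 configuration is released, giving 28. Both stereocentres go in one stroke, because C2, alpha to the carbonyl, benzylic and oxygen-substituted, is configurationally labile. The forward step must racemise C2 faster than it reduces the mismatched enantiomer, deliver hydride anti to the aryl group, and select one enantioface.

In 28 the C4–H bond is cut, giving 26. This moves ring C to the aromatic benzopyrylium level, where C2, C3 and C4 are all sp2 and no stereochemical information needs to be carried. The demand is a hydride donor that reduces the cation and not the ketone that results.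

In 26 the free O3 and O7 hydroxyls are traced back to methoxymethyl acetals and the cationic C2 to a hemiketal carbon, giving 25. One acid treatment does all three operations. The demand is acid that spares aryl benzyl ethers.

In 25 four bonds are cut: O1–C8a and C4–C4a (18 adding across 20, which is released from 12), C3–C4 (19, the enolate of 17, adding to the methide carbon of 22) and O1–C2 (hemiketal closure of 24). This is the strategic cut. Three simple pieces, 12, 17 and 18, give the whole carbon skeleton with O7 already distinct from O5. The forward step needs the oxygen of 18 on C8a and not on C4a, capture of 20 by 18 and not by 19, and C–C bond formation before 22 is lost.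

In 12 the O–S bond of the triflate is cut and the phenol is traced to 10 (through 11). The carbamate is the group that earlier directs silicon to the correct carbon, so its removal and the triflation are joined in one flask. The demand is a non-acidic sequence, since the arylsilane, activated by three oxygens, is prone to protodesilylation.

In 10 the O7 acetal is traced back to the O7 silyl ether of 8 (through 9). The silyl ether is needed while silicon is placed on carbon, and the acetal is needed for the fluoride of the key step. The demand is cleavage of O–Si without loss of the aryl C–Si bond.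

In 8 the aryl C–Si bond is cut, giving 4. The demand is lithiation at the one ring position between the carbamate and the benzyloxy group. The bulky silyl ether at the future O7 closes the two competing positions.

4 is traced through 3 and 2 to 1 by cutting the carbamate, restoring one benzyl ether and removing the O–Si bond. In 1 one of three phloroglucinol oxygens is already distinct, so a single desymmetrising step (loss of one of two equivalent benzyl groups) is all that is needed.

In 17 the acetal O–C bond is cut to give 16. In 16 the bond between the carbonyl carbon and the hydroxymethyl carbon is cut, giving 14, and the C–Cl bond of 14 leads back to 13. The hydroxymethyl carbon is added with its oxygen in place in one operation. 14 is made once and serves both this branch and the late esterification.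

## Other disconnections considered

Alternative 1: The cut is C4–C4a together with C3–O, leading back to the ring-contracted mesylate A1. In the forward sense A1 would ionise in buffered aqueous hexafluoroisopropanol, the ring A carbon C4a would shift from C3 to the exocyclic CH2 as the mesylate leaves, and water would enter at C3 with inversion to give the cis-flavan-3-ol A2.
- In its favour: the step is stereospecific, and C4a, flanked by two oxygens and para to a third, is an ideal participating carbon. The absolute configuration would be inherited from A1 and would not depend on a dynamic resolution. On this point the alternative is better than the chosen plan, whose step 13 relies on catalyst control over a ketone with no conjugated aryl group.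
- Against it: water can enter at either carbon of the bridged array, and attack at the CH2 terminus returns the five-membered skeleton. O1 can compete as neighbouring group. The O5 ether of A1 and A2 is a 3,4,5-trialkoxybenzyl ether, itself ionisable in that solvent and a second electron-rich arene; a plain benzyl ether would be the sounder choice.
- Comparison: A1 needs its own enantioselective synthesis, as a cis-2,3-disubstituted dihydrobenzofuran on a differentiated ring A, so the O5/O7 problem returns without any convergence. The free C3 hydroxyl of A2 beside a silyl ether at O7 leads to the same phenol-versus-alcohol acylation as step 14, so the two plans are equal there. The key step makes one skeletal bond and closes no additional ring, so step economy is clearly worse.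

Alternative 2: The cut is C3–C4 and O1–C2. The o-hydroxybenzyl alcohol A3 would be ionised by a chiral BINOL-derived phosphoric acid to the o-quinone methide A4, which would add the (Z)-enol benzoate A5 in a [4+2] cycloaddition to give the cis-flavan-3-yl benzoate A6.
- In its favour: ring C, both stereocentres, their cis relationship (carried over from the Z geometry) and the absolute configuration would come from one step with no later redox adjustment. On stereochemical economy and ideal step count this is better than the chosen plan. Convergence is equal.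
- Against it: the required regiochemistry joins the methide carbon C4 to the oxygen-bearing carbon of A5, against the normal polarisation of an enol derivative. A5 offers the catalyst no hydrogen-bond donor, so enantiocontrol would rest on the contact with A4 alone. A4, stabilised by the O5 and O7 donors, is a weak electrophile that can also be intercepted by a second molecule of A3.
- Comparison: the benzoate of A6 would have to be cleaved before the gallate is introduced, because the aryl gallate would not survive ester cleavage. The endgame therefore meets the same O7-versus-O3 acylation as step 14 (equal), and A3 needs the same differentiated ring A (equal). The chosen plan has closer precedent for each bond-forming event and is mechanistically the more secure.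

Alternative 3: The cut is O1–C8a. The free benzylic hydroxyl of the syn bromo alcohol A7 would be joined to the ring A bromide with copper iodide (CuI), 1,10-phenanthroline and Cs2CO3, closing ring C with retention at C2 to give the fully protected cis-flavan A8.
- In its favour: both stereocentres of A7 can be set by asymmetric dihydroxylation chemistry on an acyclic precursor and are not touched in the ring closure. O3 is a benzyl ether in A8, so O7, once desilylated, would be the only free hydroxyl and its acylation would be unambiguous. On these two points the alternative is better than the chosen plan.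
- Against it: coupling of a hindered secondary benzylic alkoxide with an electron-rich, ortho-substituted aryl bromide by monovalent copper is slow. At the temperatures needed, oxidation of the alkoxide, loss of bromine and cleavage of the aryl silyl ether by carbonate can compete. Leaving only the benzylic hydroxyl of A7 free while its neighbour is benzylated costs extra protecting-group steps, and the ring A bromide with three different oxygen substituents needs a regiocontrolled synthesis of its own.
- Comparison: the sequence is linear and clearly longer, and the key step forms one bond where the chosen step forms four.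

Key step: step 10

Assumption: 3,5-bis(benzyloxy)phenol (1), 3,4,5-tris(benzyloxy)benzoic acid (13) and N,N-dimethylformamide (18) are bought; 1 is preferred to phloroglucinol because one of its three oxygens is already distinct from the other two.

Assumption: whichever ligand enantiomer delivers the drawn product is taken for step 13; the sense of induction is to be checked on a small scale against racemic material.

Remark: in 12 silicon sits on the future C4a, the triflate on the future C8a and the benzyloxy group on the future C5, which is what the bond set of step 10 requires; the acid chloride 14 is prepared once, isolated, and divided between steps 8 and 14.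

## Steps

Step 1
Reactants: 1 3,5-bis(benzyloxy)phenol
Product: 2 [3,5-bis(benzyloxy)phenoxy]tri(propan-2-yl)silane
Conditions: TIPSCl, imidazole, CH2Cl2, rt
Reagents that add atoms: chlorotri(propan-2-yl)silane, CC(C)[Si](Cl)(C(C)C)C(C)C
Why: Silylation of the single free phenol; the bulky silyl ether marks the future O7, resists hydrogenolysis and organolithium bases, and later shields its two neighbouring ring positions from lithiation.

Step 2
Reactants: 2 [3,5-bis(benzyloxy)phenoxy]tri(propan-2-yl)silane
Product: 3 3-(benzyloxy)-5-{[tri(propan-2-yl)silyl]oxy}phenol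
Conditions: H2 (1 atm), Pd/C, EtOAc, rt, stopped after about one equivalent of H2; recovered 2 recycled
Reagents that add atoms: none
Why: Hydrogenolysis of one of two equivalent benzyl ethers; the substrate is symmetrical, so the step is statistical but has no regiochemical question, the silyl ether is inert to hydrogenolysis, and unreacted 2 is returned to the step.

Step 3
Reactants: 3 3-(benzyloxy)-5-{[tri(propan-2-yl)silyl]oxy}phenol
Product: 4 3-(benzyloxy)-5-{[tri(propan-2-yl)silyl]oxy}phenyl propan-2-ylcarbamate
Conditions: i-PrNCO, Et3N (cat.), CH2Cl2, rt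
Reagents that add atoms: 2-isocyanatopropane, CC(C)N=C=O
Why: Base-catalysed addition of the phenol to the isocyanate gives an N-monoalkyl O-aryl carbamate, a strong ortho-directing group that can later be removed under mild amine conditions.

Step 4
Reactants: 4 3-(benzyloxy)-5-{[tri(propan-2-yl)silyl]oxy}phenyl propan-2-ylcarbamate
Product: 8 3-(benzyloxy)-5-{[tri(propan-2-yl)silyl]oxy}-2-(trimethylsilyl)phenyl propan-2-ylcarbamate, via N-silyl carbamate 5 (not isolated), via aryllithium 6 (not isolated), via N-silyl C-silyl carbamate 7 (not isolated)
Conditions: TBSOTf, TMEDA, Et2O, 0 °C to rt; n-BuLi, TMEDA, −78 °C; TMSCl, −78 °C to rt; aq NH4Cl–MeOH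
Reagents that add atoms: chlorotrimethylsilane, C[Si](C)(C)Cl
Why: Directed ortho-metalation: in situ N-silylation masks the N–H, the carbamate then directs lithiation to C2, the only position that is flanked by the cooperating benzyloxy oxygen and not by the bulky silyloxy group, and quench with the chlorosilane followed by mild hydrolysis of the N–Si bond gives 8.

Step 5
Reactants: 8 3-(benzyloxy)-5-{[tri(propan-2-yl)silyl]oxy}-2-(trimethylsilyl)phenyl propan-2-ylcarbamate
Product: 10 3-(benzyloxy)-5-(methoxymethoxy)-2-(trimethylsilyl)phenyl propan-2-ylcarbamate, via phenol 9 (not isolated)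
Conditions: Bu4NF (1.05 equiv), THF, 0 °C; then MOMCl, i-Pr2NEt, 0 °C to rt
Reagents that add atoms: chloromethyl methyl ether, COCCl
Why: Fluoride cleaves the aryl O–Si bond much faster than the unactivated aryl C–SiMe3 bond, and the ammonium phenoxide is alkylated in the same flask; the O7 acetal is stable to fluoride (needed in step 10) and labile to acid (needed in step 11), and no acid touches the arylsilane.

Step 6
Reactants: 10 3-(benzyloxy)-5-(methoxymethoxy)-2-(trimethylsilyl)phenyl propan-2-ylcarbamate
Product: 12 3-(benzyloxy)-5-(methoxymethoxy)-2-(trimethylsilyl)phenyl trifluoromethanesulfonate, via silylphenol 11 (not isolated)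
Conditions: Et2NH, DBU, MeCN, 40 °C; then PhNTf2, rt
Reagents that add atoms: N-phenylbis(trifluoromethanesulfonimide), O=S(=O)(N(c1ccccc1)S(=O)(=O)C(F)(F)F)C(F)(F)F
Why: E1cB cleavage of the N–H carbamate, with diethylamine scavenging the isocyanate, frees the phenoxide, which is triflated in the same pot; this is the established non-acidic finish to an o-silylaryl triflate.

Step 7
Reactants: 13 3,4,5-tris(benzyloxy)benzoic acid
Product: 14 3,4,5-tris(benzyloxy)benzoyl chloride
Conditions: SOCl2, PhMe, 70 °C; evaporation, crystallisation from PhMe–hexane
Reagents that add atoms: thionyl chloride, O=S(Cl)Cl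
Why: Standard conversion of a carboxylic acid into its chloride through the chlorosulfite; aryl benzyl ethers tolerate the conditions, and 14 is a storable crystalline solid that is isolated once and divided between steps 8 and 14.

Step 8
Reactants: 14 3,4,5-tris(benzyloxy)benzoyl chloride
Product: 16 2-hydroxy-1-[3,4,5-tris(benzyloxy)phenyl]ethanone, via silyl ester adduct 15 (not isolated)
Conditions: (Me3SiO)2C=CHOSiMe3, SnCl4 (cat.), neat, rt to 60 °C; then 0.6 M HCl, dioxane, 85 °C
Reagents that add atoms: tris(trimethylsilyloxy)ethylene, C[Si](C)(C)OC=C(O[Si](C)(C)C)O[Si](C)(C)C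
Why: C-acylation of the ketene bis(silyl) acetal by the aroyl chloride, with a trace of Lewis acid as is usual for the less reactive aroyl chlorides, gives an alpha-silyloxy beta-keto silyl ester, and acid hydrolysis with decarboxylation leaves the hydroxymethyl ketone; the oxygenated C3 carbon is added in one operation without diazomethane.

Step 9
Reactants: 16 2-hydroxy-1-[3,4,5-tris(benzyloxy)phenyl]ethanone
Product: 17 2-(methoxymethoxy)-1-[3,4,5-tris(benzyloxy)phenyl]ethanone
Conditions: MOMCl, i-Pr2NEt, CH2Cl2, 0 °C to rt
Reagents that add atoms: chloromethyl methyl ether, COCCl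
Why: Standard acetal protection of the primary alpha-hydroxyl; the acetal tolerates enolate formation and leaves together with the O7 acetal in step 11.

Step 10
Reactants: 17 2-(methoxymethoxy)-1-[3,4,5-tris(benzyloxy)phenyl]ethanone, 12 3-(benzyloxy)-5-(methoxymethoxy)-2-(trimethylsilyl)phenyl trifluoromethanesulfonate, 18 N,N-dimethylformamide
Product: 25 5-(benzyloxy)-3,7-bis(methoxymethoxy)-2-[3,4,5-tris(benzyloxy)phenyl]-2H-chromen-2-ol (racemic hemiketal), via lithium enolate 19 (not isolated), via aryne 20 (not isolated), via benzoxete 21 (not isolated), via amino o-quinone methide 22 (not isolated), via Mannich adduct 23 (not isolated), via retro-chalcone 24 (not isolated)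
Conditions: 17, LiN(SiMe3)2, THF, −78 °C; then 12 in DMF (18, solvent), CsF (3 equiv), 0 °C to rt; H2O
Reagents that add atoms: none
Why: Proposed new method: the closest known reaction type is the three-component coupling of arynes, DMF and 1,3-dicarbonyl compounds to 2H-chromenes, extended here to the pre-formed enolate of a simple alpha-alkoxy aryl ketone, which should behave alike because the acceptor is the same iminium-type methide carbon. Fluoride attacks silicon of 12 and triflate leaves to give aryne 20; the oxygen of 18 adds to C8a, the aryne carbon remote from the C5 benzyloxy group, because that group stabilises the charge developing at the adjacent C4a inductively, and the C4a anion closes on the iminium carbon to benzoxete 21, which opens to the amino o-quinone methide 22 (O1–C8a and C4–C4a formed). Enolate 19 adds through carbon to the methide carbon C4 in a Mannich-type step (C3–C4) to give 23, and loss of dimethylamine across C3–C4 gives the o-hydroxy retro-chalcone 24. Ring C, the only ring formed, closes by 6-exo-trig attack of the C8a phenoxide on the ring B ketone carbon (O1–C2) to give hemiketal 25. No stereocentre of the target is set: C2 of 25 is an uncontrolled hemiketal carbon that is erased in step 11, where any remaining 23 or 24 converges on the same cation. The selectivities needed are the regiochemistry across the aryne, secured by the C5 benzyloxy group, and capture of 20 by 18 in preference to 19, secured by using 18 as solvent in large excess and by the slow, solubility-limited release of the aryne by CsF under anhydrous conditions.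

Step 11
Reactants: 25 5-(benzyloxy)-3,7-bis(methoxymethoxy)-2-[3,4,5-tris(benzyloxy)phenyl]-2H-chromen-2-ol
Product: 26 5-(benzyloxy)-3,7-dihydroxy-2-[3,4,5-tris(benzyloxy)phenyl]chromenylium chloride
Conditions: HCl (2 M in MeOH), EtOAc, 0 °C to rt; Et2O (precipitation)
Reagents that add atoms: hydrogen chloride, Cl
Why: Acid ionises the hemiketal to the aromatic benzopyrylium ion and cleaves both methoxymethyl acetals by transfer to methanol, while aryl benzyl ethers are stable; the salt should be isolable by precipitation, which also purifies the crude product of step 10.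

Step 12
Reactants: 26 5-(benzyloxy)-3,7-dihydroxy-2-[3,4,5-tris(benzyloxy)phenyl]chromenylium chloride
Product: 28 5-(benzyloxy)-7-hydroxy-2-[3,4,5-tris(benzyloxy)phenyl]chroman-3-one (racemic), via enol 27 (not isolated)
Conditions: Hantzsch ester (1.05 equiv), MeCN–CH2Cl2, 0 °C, Ar; pH 7 buffer
Reagents that add atoms: none
Why: Hydride transfer from the dihydropyridine to C4 of the flavylium ion gives the 4H-chromen-3-ol, which tautomerises to the ketone; the donor reduces the cation but not ketones and is used in near-stoichiometric amount, so the ketone should not be reduced further before step 13 (hydride at C2 would lead to the same ketone).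

Step 13
Reactants: 28 5-(benzyloxy)-7-hydroxy-2-[3,4,5-tris(benzyloxy)phenyl]chroman-3-one
Product: 29 (2R,3R)-5-(benzyloxy)-2-[3,4,5-tris(benzyloxy)phenyl]chromane-3,7-diol
Conditions: RuCl(p-cymene)(TsDPEN) (3 mol %, enantiomer chosen to give the 2R,3R configuration), HCO2H–Et3N (5:2), EtOAc, 30 °C, Ar
Reagents that add atoms: none
Why: Noyori asymmetric transfer hydrogenation under dynamic kinetic resolution, as known for alpha-aryl cyclic ketones: C2 racemises through the enol in the amine-containing medium, hydride enters C3 anti to the C2 aryl group so that hydroxyl and aryl end cis, and the chiral catalyst reduces preferentially the ketone enantiomer that gives C3 R, which fixes C2 as R.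

Step 14
Reactants: 29 (2R,3R)-5-(benzyloxy)-2-[3,4,5-tris(benzyloxy)phenyl]chromane-3,7-diol, 14 3,4,5-tris(benzyloxy)benzoyl chloride
Product: 30 (2R,3R)-5-(benzyloxy)-3-hydroxy-2-[3,4,5-tris(benzyloxy)phenyl]chroman-7-yl 3,4,5-tris(benzyloxy)benzoate
Conditions: 14 (1.05 equiv), Et3N (1.1 equiv), CH2Cl2, −20 to 0 °C, no DMAP
Reagents that add atoms: none
Why: Chemoselective acylation of a phenol beside a secondary alcohol: with a tertiary amine and no acyl-transfer catalyst the phenoxide should react much faster with the aroyl chloride than the hindered axial C3 hydroxyl; the stereocentres are not involved.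

Step 15
Reactants: 30 (2R,3R)-5-(benzyloxy)-3-hydroxy-2-[3,4,5-tris(benzyloxy)phenyl]chroman-7-yl 3,4,5-tris(benzyloxy)benzoate
Product: 31 epigallocatechin 7-O-gallate, (2R,3R)-3,5-dihydroxy-2-(3,4,5-trihydroxyphenyl)chroman-7-yl 3,4,5-trihydroxybenzoate
Conditions: H2 (1 atm), Pd(OH)2/C, THF–EtOAc, rt
Reagents that add atoms: none
Why: Neutral hydrogenolysis of the seven benzyl ethers; the aryl ester and both stereocentres are not affected, and the alcohol-free solvent avoids solvolysis of the activated ester.

## Compound list

1 | 3,5-bis(benzyloxy)phenol | Oc1cc(OCc2ccccc2)cc(OCc2ccccc2)c1 | starting material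
2 | [3,5-bis(benzyloxy)phenoxy]tri(propan-2-yl)silane | CC(C)[Si](Oc1cc(OCc2ccccc2)cc(OCc2ccccc2)c1)(C(C)C)C(C)C | intermediate
3 | 3-(benzyloxy)-5-{[tri(propan-2-yl)silyl]oxy}phenol | CC(C)[Si](Oc1cc(O)cc(OCc2ccccc2)c1)(C(C)C)C(C)C | intermediate
4 | 3-(benzyloxy)-5-{[tri(propan-2-yl)silyl]oxy}phenyl propan-2-ylcarbamate | CC(C)NC(=O)Oc1cc(OCc2ccccc2)cc(O[Si](C(C)C)(C(C)C)C(C)C)c1 | intermediate
5 | 3-(benzyloxy)-5-{[tri(propan-2-yl)silyl]oxy}phenyl [tert-butyl(dimethyl)silyl](propan-2-yl)carbamate | CC(C)N(C(=O)Oc1cc(OCc2ccccc2)cc(O[Si](C(C)C)(C(C)C)C(C)C)c1)[Si](C)(C)C(C)(C)C | intermediate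
6 | 2-lithio derivative of 5 (lithium on the carbon between the carbamate and the benzyloxy group) | CC(C)N(C(=O)Oc1cc(O[Si](C(C)C)(C(C)C)C(C)C)cc(OCc2ccccc2)c1[Li])[Si](C)(C)C(C)(C)C | intermediate
7 | 3-(benzyloxy)-5-{[tri(propan-2-yl)silyl]oxy}-2-(trimethylsilyl)phenyl [tert-butyl(dimethyl)silyl](propan-2-yl)carbamate | CC(C)N(C(=O)Oc1cc(O[Si](C(C)C)(C(C)C)C(C)C)cc(OCc2ccccc2)c1[Si](C)(C)C)[Si](C)(C)C(C)(C)C | intermediate
8 | 3-(benzyloxy)-5-{[tri(propan-2-yl)silyl]oxy}-2-(trimethylsilyl)phenyl propan-2-ylcarbamate | CC(C)NC(=O)Oc1cc(O[Si](C(C)C)(C(C)C)C(C)C)cc(OCc2ccccc2)c1[Si](C)(C)C | intermediate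
9 | 3-(benzyloxy)-5-hydroxy-2-(trimethylsilyl)phenyl propan-2-ylcarbamate | CC(C)NC(=O)Oc1cc(O)cc(OCc2ccccc2)c1[Si](C)(C)C | intermediate
10 | 3-(benzyloxy)-5-(methoxymethoxy)-2-(trimethylsilyl)phenyl propan-2-ylcarbamate | CC(C)NC(=O)Oc1cc(OCOC)cc(OCc2ccccc2)c1[Si](C)(C)C | intermediate
11 | 3-(benzyloxy)-5-(methoxymethoxy)-2-(trimethylsilyl)phenol | COCOc1cc(O)c([Si](C)(C)C)c(OCc2ccccc2)c1 | intermediate
12 | 3-(benzyloxy)-5-(methoxymethoxy)-2-(trimethylsilyl)phenyl trifluoromethanesulfonate | COCOc1cc(OCc2ccccc2)c([Si](C)(C)C)c(OS(=O)(=O)C(F)(F)F)c1 | intermediate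
13 | 3,4,5-tris(benzyloxy)benzoic acid | O=C(O)c1cc(OCc2ccccc2)c(OCc2ccccc2)c(OCc2ccccc2)c1 | starting material
14 | 3,4,5-tris(benzyloxy)benzoyl chloride | O=C(Cl)c1cc(OCc2ccccc2)c(OCc2ccccc2)c(OCc2ccccc2)c1 | intermediate
15 | trimethylsilyl 3-oxo-3-[3,4,5-tris(benzyloxy)phenyl]-2-[(trimethylsilyl)oxy]propanoate | C[Si](C)(C)OC(=O)C(O[Si](C)(C)C)C(=O)c1cc(OCc2ccccc2)c(OCc2ccccc2)c(OCc2ccccc2)c1 | intermediate
16 | 2-hydroxy-1-[3,4,5-tris(benzyloxy)phenyl]ethanone | OCC(=O)c1cc(OCc2ccccc2)c(OCc2ccccc2)c(OCc2ccccc2)c1 | intermediate
17 | 2-(methoxymethoxy)-1-[3,4,5-tris(benzyloxy)phenyl]ethanone | COCOCC(=O)c1cc(OCc2ccccc2)c(OCc2ccccc2)c(OCc2ccccc2)c1 | intermediate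
18 | N,N-dimethylformamide | CN(C)C=O | starting material
19 | lithium (Z)-2-(methoxymethoxy)-1-[3,4,5-tris(benzyloxy)phenyl]ethen-1-olate | COCO/C=C(\O[Li])c1cc(OCc2ccccc2)c(OCc2ccccc2)c(OCc2ccccc2)c1 | intermediate
20 | 3-(benzyloxy)-5-(methoxymethoxy)benzyne | COCOC1=CC#CC(OCc2ccccc2)=C1 | intermediate
21 | 3-(benzyloxy)-5-(methoxymethoxy)-N,N-dimethyl-2H-benzo[b]oxet-2-amine | COCOc1cc(OCc2ccccc2)c2C(N(C)C)Oc2c1 | intermediate
22 | 5-(benzyloxy)-6-[(dimethylamino)methylidene]-3-(methoxymethoxy)cyclohexa-2,4-dien-1-one | CN(C)C=C1C(=O)C=C(OCOC)C=C1OCc2ccccc2 | intermediate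
23 | 3-[2-(benzyloxy)-6-hydroxy-4-(methoxymethoxy)phenyl]-3-(dimethylamino)-2-(methoxymethoxy)-1-[3,4,5-tris(benzyloxy)phenyl]propan-1-one (mixture of diastereomers) | CN(C)C(c1c(O)cc(OCOC)cc1OCc1ccccc1)C(OCOC)C(=O)c1cc(OCc2ccccc2)c(OCc2ccccc2)c(OCc2ccccc2)c1 | intermediate
24 | 3-[2-(benzyloxy)-6-hydroxy-4-(methoxymethoxy)phenyl]-2-(methoxymethoxy)-1-[3,4,5-tris(benzyloxy)phenyl]prop-2-en-1-one (alkene geometry not fixed) | COCOC(=Cc1c(O)cc(OCOC)cc1OCc1ccccc1)C(=O)c1cc(OCc2ccccc2)c(OCc2ccccc2)c(OCc2ccccc2)c1 | intermediate
25 | 5-(benzyloxy)-3,7-bis(methoxymethoxy)-2-[3,4,5-tris(benzyloxy)phenyl]-2H-chromen-2-ol (racemic) | COCOc1cc(OCc3ccccc3)c2C=C(OCOC)C(O)(c3cc(OCc4ccccc4)c(OCc4ccccc4)c(OCc4ccccc4)c3)Oc2c1 | intermediate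
26 | 5-(benzyloxy)-3,7-dihydroxy-2-[3,4,5-tris(benzyloxy)phenyl]chromenylium chloride | Oc1cc(OCc2ccccc2)c2cc(O)c(-c3cc(OCc4ccccc4)c(OCc4ccccc4)c(OCc4ccccc4)c3)[o+]c2c1.[Cl-] | intermediate
27 | 5-(benzyloxy)-2-[3,4,5-tris(benzyloxy)phenyl]-4H-chromene-3,7-diol | Oc1cc(OCc2ccccc2)c2c(c1)OC(c1cc(OCc3ccccc3)c(OCc3ccccc3)c(OCc3ccccc3)c1)=C(O)C2 | intermediate
28 | 5-(benzyloxy)-7-hydroxy-2-[3,4,5-tris(benzyloxy)phenyl]chroman-3-one (racemic) | O=C1Cc2c(OCc3ccccc3)cc(O)cc2OC1c1cc(OCc2ccccc2)c(OCc2ccccc2)c(OCc2ccccc2)c1 | intermediate
29 | (2R,3R)-5-(benzyloxy)-2-[3,4,5-tris(benzyloxy)phenyl]chromane-3,7-diol | Oc1cc(OCc2ccccc2)c2c(c1)O[C@H](c1cc(OCc3ccccc3)c(OCc3ccccc3)c(OCc3ccccc3)c1)[C@H](O)C2 | intermediate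
30 | (2R,3R)-5-(benzyloxy)-3-hydroxy-2-[3,4,5-tris(benzyloxy)phenyl]chroman-7-yl 3,4,5-tris(benzyloxy)benzoate | O=C(Oc1cc(OCc2ccccc2)c2c(c1)O[C@H](c1cc(OCc3ccccc3)c(OCc3ccccc3)c(OCc3ccccc3)c1)[C@H](O)C2)c1cc(OCc2ccccc2)c(OCc2ccccc2)c(OCc2ccccc2)c1 | intermediate
31 | epigallocatechin 7-O-gallate, (2R,3R)-3,5-dihydroxy-2-(3,4,5-trihydroxyphenyl)chroman-7-yl 3,4,5-trihydroxybenzoate | O=C(Oc1cc(O)c2c(c1)O[C@H](c1cc(O)c(O)c(O)c1)[C@H](O)C2)c1cc(O)c(O)c(O)c1 | target

## Step count and least certain steps

Total step count: 15. Longest linear sequence: 12 steps (steps 1 to 6 and 10 to 15, from 1). The ketone branch (steps 7, 8 and 9) joins at step 10, and 14 from step 7 is used again in step 14.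

Step 10 (key step, labelled as a proposed new method). The most likely failure is capture of the aryne by the enolate itself (direct arylation at carbon or oxygen) in competition with addition of the formamide. The second is loss of the amino o-quinone methide, by adventitious water or by a second aryne, before the C3–C4 bond forms. Both arise because a simple ketone enolate is more basic and more nucleophilic than the stabilised carbanions for which the coupling is established. The fallback uses known chemistry only, sets out from 12 and comes back at 26. Treatment of 12 with CsF in 18 without any enolate, followed by aqueous work-up, gives by the established two-component aryne–formamide reaction and hydrolysis of 22 the salicylaldehyde 2-(benzyloxy)-6-hydroxy-4-(methoxymethoxy)benzaldehyde F1, with the same regiochemistry as in step 10. F1 and 17 are then condensed with HCl in EtOAc–MeOH. This is the classical acid-mediated aldol condensation and cyclodehydration of a salicylaldehyde with an alpha-oxygenated aryl ketone; both acetals are lost in the same operation and 26 precipitates.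

Step 13. Racemisation at C2 may be too slow relative to reduction, which would erode enantiomeric purity or leave trans material. Enantioface discrimination may also be weak, because the carbonyl has no directly conjugated aryl group for the catalyst to recognise. The fallback sets out from 28 and comes back at 29. Reduction with LiBH(s-Bu)3 in THF at −78 °C, which attacks anti to the C2 aryl group, gives the racemic cis diol: 29 together with its mirror image (2S,3S)-5-(benzyloxy)-2-[3,4,5-tris(benzyloxy)phenyl]chromane-3,7-diol F2. The racemate is resolved by preparative chromatography on a chiral stationary phase, and the (2R,3R) fraction is 29.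

Step 4. Deprotonation may occur at a wrong site: at a benzylic CH2 with ensuing Wittig rearrangement, or at a ring position next to the silyl ether. The carbamoyl group may also migrate if the lithiated species warms. The fallback sets out from 2 and comes back at 8; it fixes the regiochemistry by symmetry. Treatment of 2 with n-BuLi in THF at 0 °C lithiates the only ring position between the two benzyloxy groups, giving [2,6-bis(benzyloxy)-4-{[tri(propan-2-yl)silyl]oxy}phenyl]lithium F3. Quench with TMSCl gives [3,5-bis(benzyloxy)-4-(trimethylsilyl)phenoxy]tri(propan-2-yl)silane F4. Partial hydrogenolysis (H2, Pd/C, EtOAc) removes one of its two equivalent benzyl groups to give 3-(benzyloxy)-5-{[tri(propan-2-yl)silyl]oxy}-2-(trimethylsilyl)phenol F5. Addition of F5 to i-PrNCO (Et3N cat.) gives 8.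

Step 14. Chemoselectivity may be lost, with acylation of the C3 hydroxyl in addition to O7. The fallback sets out from 28 and comes back at 30; it reverses the order so that the phenol is the only hydroxyl present when the acyl group is introduced. Acylation of 28 with 14 and Et3N in CH2Cl2 at −20 °C gives racemic 5-(benzyloxy)-3-oxo-2-[3,4,5-tris(benzyloxy)phenyl]chroman-7-yl 3,4,5-tris(benzyloxy)benzoate F6. Transfer hydrogenation of F6 under the conditions of step 13 gives 30 directly.

## Further compounds

F1 | step 10 | 2-(benzyloxy)-6-hydroxy-4-(methoxymethoxy)benzaldehyde | COCOc1cc(O)c(C=O)c(OCc2ccccc2)c1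
F2 | step 13 | (2S,3S)-5-(benzyloxy)-2-[3,4,5-tris(benzyloxy)phenyl]chromane-3,7-diol (mirror image of 29, formed with it as the racemate) | Oc1cc(OCc2ccccc2)c2c(c1)O[C@@H](c1cc(OCc3ccccc3)c(OCc3ccccc3)c(OCc3ccccc3)c1)[C@@H](O)C2
F3 | step 4 | [2,6-bis(benzyloxy)-4-{[tri(propan-2-yl)silyl]oxy}phenyl]lithium | CC(C)[Si](Oc1cc(OCc2ccccc2)c([Li])c(OCc2ccccc2)c1)(C(C)C)C(C)C
F4 | step 4 | [3,5-bis(benzyloxy)-4-(trimethylsilyl)phenoxy]tri(propan-2-yl)silane | CC(C)[Si](Oc1cc(OCc2ccccc2)c([Si](C)(C)C)c(OCc2ccccc2)c1)(C(C)C)C(C)C
F5 | step 4 | 3-(benzyloxy)-5-{[tri(propan-2-yl)silyl]oxy}-2-(trimethylsilyl)phenol | CC(C)[Si](Oc1cc(O)c([Si](C)(C)C)c(OCc2ccccc2)c1)(C(C)C)C(C)C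
F6 | step 14 | 5-(benzyloxy)-3-oxo-2-[3,4,5-tris(benzyloxy)phenyl]chroman-7-yl 3,4,5-tris(benzyloxy)benzoate (racemic) | O=C1Cc2c(OCc3ccccc3)cc(OC(=O)c3cc(OCc4ccccc4)c(OCc4ccccc4)c(OCc4ccccc4)c3)cc2OC1c1cc(OCc2ccccc2)c(OCc2ccccc2)c(OCc2ccccc2)c1
A1 | alternative 1 | {(2S,3S)-2-[3,4,5-tris(benzyloxy)phenyl]-4-{[3,4,5-tris(benzyloxy)benzyl]oxy}-6-{[tri(propan-2-yl)silyl]oxy}-2,3-dihydro-1-benzofuran-3-yl}methyl methanesulfonate (2,3-cis) | CC(C)[Si](C(C)C)(C(C)C)Oc1cc(OCc3cc(OCc4ccccc4)c(OCc4ccccc4)c(OCc4ccccc4)c3)c2c(c1)O[C@H](c1cc(OCc3ccccc3)c(OCc3ccccc3)c(OCc3ccccc3)c1)[C@@H]2COS(C)(=O)=O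
A2 | alternative 1 | (2R,3R)-2-[3,4,5-tris(benzyloxy)phenyl]-5-{[3,4,5-tris(benzyloxy)benzyl]oxy}-7-{[tri(propan-2-yl)silyl]oxy}chroman-3-ol | CC(C)[Si](C(C)C)(C(C)C)Oc1cc(OCc3cc(OCc4ccccc4)c(OCc4ccccc4)c(OCc4ccccc4)c3)c2c(c1)O[C@H](c1cc(OCc3ccccc3)c(OCc3ccccc3)c(OCc3ccccc3)c1)[C@H](O)C2
A3 | alternative 2 | 3-(benzyloxy)-2-(hydroxymethyl)-5-{[tri(propan-2-yl)silyl]oxy}phenol | CC(C)[Si](C(C)C)(C(C)C)Oc1cc(O)c(CO)c(OCc2ccccc2)c1
A4 | alternative 2 | 5-(benzyloxy)-6-methylidene-3-{[tri(propan-2-yl)silyl]oxy}cyclohexa-2,4-dien-1-one | C=C1C(=O)C=C(O[Si](C(C)C)(C(C)C)C(C)C)C=C1OCc1ccccc1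
A5 | alternative 2 | (Z)-2-[3,4,5-tris(benzyloxy)phenyl]ethenyl benzoate | O=C(O/C=C\c1cc(OCc2ccccc2)c(OCc2ccccc2)c(OCc2ccccc2)c1)c1ccccc1
A6 | alternative 2 | (2R,3R)-5-(benzyloxy)-2-[3,4,5-tris(benzyloxy)phenyl]-7-{[tri(propan-2-yl)silyl]oxy}chroman-3-yl benzoate | CC(C)[Si](C(C)C)(C(C)C)Oc1cc(OCc3ccccc3)c2c(c1)O[C@H](c1cc(OCc3ccccc3)c(OCc3ccccc3)c(OCc3ccccc3)c1)[C@H](OC(=O)c1ccccc1)C2
A7 | alternative 3 | (1R,2R)-2-(benzyloxy)-3-[2-(benzyloxy)-6-bromo-4-{[tri(propan-2-yl)silyl]oxy}phenyl]-1-[3,4,5-tris(benzyloxy)phenyl]propan-1-ol | CC(C)[Si](C(C)C)(C(C)C)Oc1cc(OCc2ccccc2)c(C[C@@H](OCc2ccccc2)[C@H](O)c2cc(OCc3ccccc3)c(OCc3ccccc3)c(OCc3ccccc3)c2)c(Br)c1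
A8 | alternative 3 | (2R,3R)-3,5-bis(benzyloxy)-2-[3,4,5-tris(benzyloxy)phenyl]-7-{[tri(propan-2-yl)silyl]oxy}chromane | CC(C)[Si](C(C)C)(C(C)C)Oc1cc(OCc3ccccc3)c2c(c1)O[C@H](c1cc(OCc3ccccc3)c(OCc3ccccc3)c(OCc3ccccc3)c1)[C@H](OCc1ccccc1)C2
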